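I began with an easy division: each charge over the last target reading of its run. I called that the price, the reciprocal of the yield: starting material charged per target made.

| flask | starting material | time |
|---|---|---|
| west | 0.250 M |  |
| north-east | 0.100 M |  |
| south-east | 0.380 M |  |
| north-west | 0.750 M | 6.4 min |

| run | time / min | [target] / M |
|---|---|---|
| west run | 0.28 | 0.0174 |
| west run | 0.86 | 0.0345 |
| west run | 1.6 | 0.0573 |
| west run | 2.6 | 0.0680 |
| west run | 3.7 | 0.0784 |
| west run | 5.0 | 0.0786 |
| west run | 6.4 | 0.0811 |
| north-east run | 0.28 | 0.0106 |
| north-east run | 0.86 | 0.0191 |
| north-east run | 1.6 | 0.0273 |
| north-east run | 2.6 | 0.0309 |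
| north-east run | 3.7 | 0.0378 |
| north-east run | 5.0 | 0.0356 |
| north-east run | 6.4 | 0.0392 |
| south-east run | 0.28 | 0.0271 |
| south-east run | 0.86 | 0.0545 |
| south-east run | 1.6 | 0.0765 |
| south-east run | 2.6 | 0.0970 |
| south-east run | 3.7 | 0.1056 |
| south-east run | 5.0 | 0.1148 |
| south-east run | 6.4 | 0.1131 |

(readings scatter by 0.002 M)

- Overall: starting material -> target.
- Constant volume, constant temperature.
- An order is taken over about fifteen percent of the charge, up and down.

1. apparent order in [starting material] of the starting rate, round the charge of the west run (the rate where two percent of its starting material have turned into target) (one fixed amount of target, the same in the runs compared)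
2. target in the north-west run at 6.4 min, as a share of the starting material charged

| Run | Charge | Last target | Price |
|---|---|---|---|
| north-east | 0.100 M | 0.0392 M | 2.55 |
| west | 0.250 M | 0.0811 M | 3.08 |
| south-east | 0.380 M | 0.1131 M | 3.36 |

Two readings looked contradictory. At 1.6 min the north-east run stood at 69.6% of its last reading and the south-east run at 67.6%. That is a clock indifferent to charge, as with first-order steps. But first-order steps keep one share at any charge, and the last shares were 39.2% and 29.8%.

I supposed that starting material went to target at first order and was also lost by a first-order and a second-order route. A second-order loss costs more at a higher charge, so the price should climb roughly in a straight line. The price slope, the rise in price per molar of charge, read 2.89 M⁻¹ from the outer runs. The west run, kept out, lay on the line at 2.98. At zero charge the line stood at 2.26, not 1, which pointed to a loss independent of charge. At 0.750 M it gave a price of 4.43, so a share of 22.6%. A first-order target step gave me an order of 1.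

The forecast gave order 0.8 and share 25%: “The run is essentially at plateau by 6.4 min, so I expect about 25%.”

The flask gave order 1.0 and share 22.8%, a price of 4.39.

    starting material → target (0.2664 min⁻¹)
    2 starting material → side product (0.9840 M⁻¹ min⁻¹)
    starting material → decomposed substrate (0.2976 min⁻¹)

The north-west share was held down by the loss of starting material to decomposed substrate, worth 8 percentage points. Without that loss, the target step at vanishing charge stands at a price of 1.22 at 6.4 min, not 1, since that step is unfinished then. With my price slope carried over as an estimate, the north-west price comes to 3.39 and the share to 29.5%. The simulated north-west run without that loss gave 30.9%, a price of 3.24.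

(All runs were computed on assumed constants, noise included.)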